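Set the blue run beside the red run before reading anything else in this flask.

| flask | substrate | coupling partner | catalyst | time |
|---|---|---|---|---|
| blue | 250 mM | 275 mM | 7.50 mM |  |
| red | 150 mM | 175 mM | 7.50 mM |  |
| grey | 750 mM | 275 mM | 7.50 mM |  |
| ochre | 250 mM | 410 mM | 7.50 mM |  |
| teal | 250 mM | 275 mM | 7.50 mM | 100 min |

- blue run (time / min: [target] / mM): 1.0: 7.9; 1.8: 13.3; 3.0: 23.6; 5.2: 33.4; 8.9: 50.3; 15: 68.8; 26: 95.8
- red run (time / min: [target] / mM): 1.0: 5.3; 1.8: 9.6; 3.0: 10.1; 5.2: 18.6; 8.9: 24.3; 15: 36.0; 26: 48.3
- grey run (time / min: [target] / mM): 1.0: 21.2; 1.8: 37.2; 3.0: 52.4; 5.2: 77.7; 8.9: 112.1; 15: 144.2; 26: 177.6
- ochre run (time / min: [target] / mM): 1.0: 14.3; 1.8: 15.1; 3.0: 31.5; 5.2: 41.9; 8.9: 64.0; 15: 86.7; 26: 113.6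

(each reading ± 2 mM)

1. order of the initial rate in [coupling partner], near the charge of the blue run, the rate being that where two percent of its substrate are target
2. order of the initial rate in [substrate], near the charge of the blue run, the rate being that where two percent of its substrate are target (one fixed amount of target, the same in the runs compared)
3. the red run starts with 100 mM less of substrate and of coupling partner than the blue run, and with no target. Compared where both hold the same amount of substrate, once fifteen percent of what the red run was charged with has turned into target, is the red run faster, slower or alike (within a tenth)?
4. target in the teal run at 100 min, as a share of the substrate charged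

- Overall: substrate + coupling partner -> target, with catalyst as catalyst.
- Constant volume, constant temperature.
- Bound and free are read together.
- An order is taken over about fifteen percent of the charge, up and down.

*What do the blue and red charges share?* They share the excess of coupling partner over substrate: 25.0 mM in the blue run and 25.0 mM in the red run. The overall reaction uses the two one to one. So when the blue run has used 100 mM of substrate, its balance reads [substrate] 150 mM and [coupling partner] 175 mM, which is the red charge.

*Where is the zero of the scale?* At a ratio of one. If the rate followed the concentrations given by the balance, the two runs would match at equal [substrate].

*What do the readings give?* The red run makes 18.6 mM in its first 5.2 min, a mean rate of 3.58 mM/min at about 141 mM of substrate. Between its last two readings, the blue run makes target at 2.45 mM/min at about 168 mM of substrate. The quotient, 1.46, is my same-excess ratio: the rate of a fresh run over the rate of an older run with the same excess, at nearly equal [substrate].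

*But the two intervals don't hold equal [substrate]. Is that fair?* The mismatch works against the result. The blue interval is richer in substrate than the red one, yet its rate is lower. At the same [coupling partner], the grey run, with its higher [substrate], makes target faster than the blue run. Matching the intervals should therefore raise the ratio, and I take 1.46 as a lower reading.

*And the scatter?* Carried through the three readings, it gives 0.219, so the ratio stands 2.10 standard deviations above one.

*What does a ratio above one say?* The older run differs from the fresh run in something other than its [substrate]. That could be the target it carries, the age of its catalyst, or less coupling partner than its balance says. This one ratio doesn't separate these.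

*What do you commit to?* The red run is faster at the asked point, which lies beyond the last blue reading, and its ratio is above 1.46. The teal run has the blue charge, so I carry the blue decline into it rather than integrating a constant coefficient.

The forecast gave 0.68 in [coupling partner], 0.92 in [substrate], faster and 66%, and said of the decline: “this looks like product inhibition”.

The simulation gives 0.85 in [coupling partner], 0.94 in [substrate], faster and 54.3%.

    catalyst + substrate ⇌ catalyst-substrate complex, settled at all times (4.310 /M)
    catalyst + coupling partner ⇌ catalyst-reagent complex, settled at all times (5.680 /M)
    catalyst-substrate complex + catalyst-reagent complex → target + 2 catalyst (216.6 /M/min)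
    2 coupling partner → lost reagent (0.1206 /M/min)
    substrate + coupling partner → target (0.09900 /M/min)

The same-excess ratio stood at 1.46 on the readings; at the asked point, later in the blue run, it is 4.2. With the conversion of two coupling partner into lost reagent taken away, that ratio falls to 1.0, the zero of the scale, so this step is the reason for the gap between the red and blue runs. The teal run, with the blue charge, shows the same step in its yield: target reaches 54.3% of the substrate charged at 100 min, against 85.6% without the step.

The readings were computed with made-up constants.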